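Retrosynthesis: after removal of the silyl groups and the C4 acetate, the exocyclic C3=C1' bond is cut (aldol, dehydration) into γ-lactone 10 and chain aldehyde 22. The lactone O1–C5 bond is then cut (palladium allylic lactonisation) to acyclic acid 9, C2–C3 of 9 and C2'–C3' of 22 by acetate aldols, and the chain C10'–O ether bond by alkylation.
Forward: the γ-lactone (O1, C2, C3, C4, C5), the only ring made, closes in step 8; the nerol/p-coumarate chain is joined at C3 in step 17 and becomes the C3=C1' alkene in step 18; acetate exchange and desilylation finish.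
Stereochemistry: C4 comes from a thiazolidinethione acetate aldol, C5 from C4 in step 8, and C3' from a second auxiliary aldol. 8'Z comes from nerol, 4'E from SeO2 oxidation, the arylpropenyl E from p-coumarate, and C3=C1' E from E1cB elimination.
Enabling feature: C5 is an allylic C–O stereocentre, O1–C5–CH=C(CH3)2, whose alkene ends in a carbon bearing two methyl groups. The π-allyl palladium complex that delivers C5 can therefore exchange faces at that terminus, and both diastereomeric complexes can drain to the trans-4,5 lactone.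

Key step: step 8

Assumption: in step 8 the (R,R) enantiomer of the DACH-phenyl Trost ligand is taken as the one whose preference matches that of the C4 silyloxy group; the other enantiomer is used if a trial shows the pairing to be mismatched.
Assumption: 6 and 19 are bought (each is otherwise one N-acetylation of commercial 4-benzyl-1,3-thiazolidine-2-thione), and 11 is the commercial methyl ester of p-coumaric acid.
In the names below, Ar = 4-(triisopropylsilyloxy)phenyl and (E)-ArCH=CHCH2O is the (2E)-3-arylprop-2-en-1-yloxy group.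

Step 1
Reactants: 1 2-methylbut-3-yn-2-ol
Product: 2 4-methylpent-2-yne-1,4-diol
Conditions: n-BuLi (2.1 equiv), THF, −78 → 0 °C; (CH2O)n, 0 °C → rt; H2O
Reagents that add atoms: paraformaldehyde (formaldehyde), C=O
Why: Double deprotonation gives the alkoxide–acetylide, whose carbon terminus adds to formaldehyde (acetylide hydroxymethylation).

Step 2
Reactants: 2 4-methylpent-2-yne-1,4-diol
Product: 3 (2E)-4-methylpent-2-ene-1,4-diol
Conditions: LiAlH4 (2.5 equiv), THF, 0 °C → reflux; H2O, aq NaOH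
Reagents that add atoms: none
Why: Hydroxyl-directed trans-hydroalumination of the propargylic alcohol and protonolysis of the vinyl–aluminium bond give the E alkene only.

Step 3
Reactants: 3 (2E)-4-methylpent-2-ene-1,4-diol
Product: 4 (2E)-4-hydroxy-4-methylpent-2-enal
Conditions: MnO2 (activated, 15 equiv), CH2Cl2, rt
Reagents that add atoms: none
Why: MnO2 oxidation is selective for the primary allylic alcohol, and the tertiary alcohol has no carbinol hydrogen to lose.

Step 4
Reactants: 4 (2E)-4-hydroxy-4-methylpent-2-enal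
Product: 5 methyl (3E)-2-methyl-5-oxopent-3-en-2-yl carbonate
Conditions: ClCO2Me (3 equiv), pyridine (6 equiv), DMAP (0.2 equiv), CH2Cl2, 0 °C → rt
Reagents that add atoms: methyl chloroformate, COC(=O)Cl
Why: DMAP/pyridine-promoted acylation of the unhindered dimethylcarbinol by the chloroformate (carbonate formation) needs no strong base, which the enal would not survive, and the E geometry rules out cyclisation.

Step 5
Reactants: 5 methyl (3E)-2-methyl-5-oxopent-3-en-2-yl carbonate; 6 1-[(4R)-4-benzyl-2-thioxo-1,3-thiazolidin-3-yl]ethan-1-one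
Product: 7 (3S,4E)-1-[(4R)-4-benzyl-2-thioxo-1,3-thiazolidin-3-yl]-3-hydroxy-6-(methoxycarbonyloxy)-6-methylhept-4-en-1-one
Conditions: 6, TiCl4 (1.05 equiv), i-Pr2NEt (1.1 equiv), CH2Cl2, −78 → −40 °C; then 5, −78 °C
Reagents that add atoms: none
Why: Nagao-type acetate aldol addition of the chlorotitanium enolate of 6 through a thiocarbonyl-chelated chair transition state, with the aldehyde on the enolate face opposite the benzyl group, should set C3 as S (the later C4), the minor diastereomer being removed by chromatography.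

Step 6
Reactants: 7 (3S,4E)-1-[(4R)-4-benzyl-2-thioxo-1,3-thiazolidin-3-yl]-3-hydroxy-6-(methoxycarbonyloxy)-6-methylhept-4-en-1-one
Product: 8 (3S,4E)-1-[(4R)-4-benzyl-2-thioxo-1,3-thiazolidin-3-yl]-6-(methoxycarbonyloxy)-6-methyl-3-(triethylsilyloxy)hept-4-en-1-one
Conditions: Et3SiOTf (1.3 equiv), 2,6-lutidine (2 equiv), CH2Cl2, −78 °C
Reagents that add atoms: triethylsilyl trifluoromethanesulfonate, CC[Si](CC)(CC)OS(=O)(=O)C(F)(F)F
Why: A silyl triflate with a hindered pyridine base silylates the secondary allylic alcohol at low temperature without touching the acyl thiazolidinethione or the carbonate (standard O-silylation).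

Step 7
Reactants: 8 (3S,4E)-1-[(4R)-4-benzyl-2-thioxo-1,3-thiazolidin-3-yl]-6-(methoxycarbonyloxy)-6-methyl-3-(triethylsilyloxy)hept-4-en-1-one
Product: 9 (3S,4E)-6-(methoxycarbonyloxy)-6-methyl-3-(triethylsilyloxy)hept-4-enoic acid
Conditions: LiOH (2.2 equiv), THF/H2O 4:1, 0 °C; 1 M HCl to pH 4, 0 °C
Reagents that add atoms: lithium hydroxide in water, [Li+].[OH-]
Why: Hydroxide cleaves the activated, twisted N-acyl thiazolidinethione at 0 °C far faster than the hindered tertiary alkyl carbonate (acyl substitution), and the carboxylate formed resists β-elimination of the silyloxy group.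

Step 8
Reactants: 9 (3S,4E)-6-(methoxycarbonyloxy)-6-methyl-3-(triethylsilyloxy)hept-4-enoic acid
Product: 10 (4S,5R)-5-(2-methylprop-1-en-1-yl)-4-(triethylsilyloxy)dihydrofuran-2(3H)-one
Conditions: Pd2(dba)3·CHCl3 (2.5 mol %), (R,R)-DACH-phenyl Trost ligand (7.5 mol %), Et3N (1.0 equiv), degassed CH2Cl2, rt
Reagents that add atoms: none
Why: Zerovalent palladium ionises the tertiary allylic carbonate of 9 with loss of CO2 and methoxide, which leaves the carboxylate facing a syn-configured 1,1-dimethyl-3-alkyl π-allyl unit; the closest known reaction type is the Tsuji–Trost allylic substitution with a carboxylate nucleophile, run as a dynamic kinetic lactonisation. The γ-lactone (O1, C2, C3, C4, C5) closes by 5-exo attack of the carboxylate oxygen on the secondary allyl terminus anti to palladium, which forms O1–C5 and leaves the 2-methylprop-1-enyl group as the trisubstituted alkene. The new stereocentre C5 is controlled by the silyloxy-bearing centre C4, reinforced by the chiral ligand: the two diastereomeric complexes interconvert by η3–η1–η3 isomerisation at the terminus that carries two identical methyl groups, and the one that closes with the allyl chain trans to the silyloxy group should react faster. The allylic lactone can re-ionise as well, so a cis isomer is returned to the equilibrating pool and the more stable trans-4,5 lactone should accumulate. The step needs attack at the secondary and not the tertiary terminus and a trans C4/C5 relationship; the first is secured because the alternative is a seven-membered lactone holding an E alkene, the second by the C4 silyloxy group under these equilibrating conditions, while fast intramolecular capture should keep elimination to the diene in check.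

Step 9
Reactants: 11 methyl (2E)-3-(4-hydroxyphenyl)prop-2-enoate
Product: 12 methyl (2E)-3-[4-(triisopropylsilyloxy)phenyl]prop-2-enoate
Conditions: i-Pr3SiCl (1.2 equiv), imidazole (2.5 equiv), DMF, rt
Reagents that add atoms: chlorotriisopropylsilane, CC(C)[Si](Cl)(C(C)C)C(C)C
Why: Imidazole-promoted silylation of the phenol, the triisopropylsilyl group being chosen because it resists the alkoxide of step 12 and the bases of steps 17 and 18.

Step 10
Reactants: 12 methyl (2E)-3-[4-(triisopropylsilyloxy)phenyl]prop-2-enoate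
Product: 13 (2E)-3-[4-(triisopropylsilyloxy)phenyl]prop-2-en-1-ol
Conditions: i-Bu2AlH (2.5 equiv), CH2Cl2, −78 → 0 °C; aq KNaC4H4O6 work-up
Reagents that add atoms: none
Why: i-Bu2AlH reduces the conjugated ester by 1,2-addition to the allylic alcohol and leaves the alkene and the aryl silyl ether.

Step 11
Reactants: 14 nerol, (2Z)-3,7-dimethylocta-2,6-dien-1-ol
Product: 15 neryl bromide, (2Z)-1-bromo-3,7-dimethylocta-2,6-diene
Conditions: PBr3 (0.4 equiv), pyridine (cat.), Et2O, −10 °C; used crude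
Reagents that add atoms: phosphorus tribromide, BrP(Br)Br
Why: PBr3 converts the primary allylic alcohol into the bromide by SN2 displacement at low temperature with the Z alkene retained.

Step 12
Reactants: 13 (2E)-3-[4-(triisopropylsilyloxy)phenyl]prop-2-en-1-ol; 15 neryl bromide
Product: 16 triisopropyl{4-[(1E)-3-{[(2Z)-3,7-dimethylocta-2,6-dien-1-yl]oxy}prop-1-en-1-yl]phenoxy}silane
Conditions: NaH (1.2 equiv), THF, 0 °C; then 15 (1.2 equiv), Bu4NI (0.1 equiv), 0 °C → rt
Reagents that add atoms: none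
Why: Williamson ether synthesis, in which the sodium alkoxide of 13 displaces the primary allylic bromide by SN2 faster than it attacks the hindered aryl silyl ether.

Step 13
Reactants: 16 triisopropyl{4-[(1E)-3-{[(2Z)-3,7-dimethylocta-2,6-dien-1-yl]oxy}prop-1-en-1-yl]phenoxy}silane
Product: 18 (2E,6Z)-2,6-dimethyl-8-[(E)-ArCH=CHCH2O]octa-2,6-dienal, via allylic alcohol 17 (not isolated)
Conditions: SeO2 (0.3 equiv), t-BuOOH (3 equiv), salicylic acid (0.1 equiv), CH2Cl2, 0 °C → rt; crude mixture then MnO2 (15 equiv), CH2Cl2, rt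
Reagents that add atoms: selenium dioxide, O=[Se]=O (oxygen donor, kept turning over by tert-butyl hydroperoxide, CC(C)(C)OO)
Why: SeO2 allylic oxidation (ene reaction then [2,3]-sigmatropic shift) attacks the E-methyl group of the most electron-rich, gem-dimethyl alkene and keeps the new alkene E, and MnO2 brings the alcohol part of the mixture to the same enal.

Step 14
Reactants: 18 (2E,6Z)-2,6-dimethyl-8-[(E)-ArCH=CHCH2O]octa-2,6-dienal; 19 1-[(4S)-4-benzyl-2-thioxo-1,3-thiazolidin-3-yl]ethan-1-one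
Product: 20 (3R,4E,8Z)-1-[(4S)-4-benzyl-2-thioxo-1,3-thiazolidin-3-yl]-3-hydroxy-4,8-dimethyl-10-[(E)-ArCH=CHCH2O]deca-4,8-dien-1-one
Conditions: 19, TiCl4 (1.0 equiv), i-Pr2NEt (1.1 equiv), CH2Cl2, −78 → −40 °C; then 18, −78 °C
Reagents that add atoms: none
Why: The same chelate-controlled Nagao acetate aldol as in step 5, now with the enantiomeric (4S) auxiliary, should set C3 of the chain (the later C3') as R.

Step 15
Reactants: 20 (3R,4E,8Z)-1-[(4S)-4-benzyl-2-thioxo-1,3-thiazolidin-3-yl]-3-hydroxy-4,8-dimethyl-10-[(E)-ArCH=CHCH2O]deca-4,8-dien-1-one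
Product: 21 (3R,4E,8Z)-1-[(4S)-4-benzyl-2-thioxo-1,3-thiazolidin-3-yl]-3-(tert-butyldimethylsilyloxy)-4,8-dimethyl-10-[(E)-ArCH=CHCH2O]deca-4,8-dien-1-one
Conditions: t-BuMe2SiOTf (1.3 equiv), 2,6-lutidine (2.5 equiv), CH2Cl2, −78 → 0 °C
Reagents that add atoms: tert-butyldimethylsilyl trifluoromethanesulfonate, CC(C)(C)[Si](C)(C)OS(=O)(=O)C(F)(F)F
Why: Silyl triflate/2,6-lutidine protection of the hindered allylic alcohol as the tert-butyldimethylsilyl ether, which will outlast the triethylsilyl ether in step 19.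

Step 16
Reactants: 21 (3R,4E,8Z)-1-[(4S)-4-benzyl-2-thioxo-1,3-thiazolidin-3-yl]-3-(tert-butyldimethylsilyloxy)-4,8-dimethyl-10-[(E)-ArCH=CHCH2O]deca-4,8-dien-1-one
Product: 22 (3R,4E,8Z)-3-(tert-butyldimethylsilyloxy)-4,8-dimethyl-10-[(E)-ArCH=CHCH2O]deca-4,8-dienal
Conditions: i-Bu2AlH (1.3 equiv), CH2Cl2, −78 °C; aq KNaC4H4O6 work-up
Reagents that add atoms: none
Why: i-Bu2AlH adds once to the N-acyl thiazolidinethione and the tetrahedral aluminium adduct collapses only on work-up, so the aldehyde is released directly (partial reduction of an activated amide).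

Step 17
Reactants: 10 (4S,5R)-5-(2-methylprop-1-en-1-yl)-4-(triethylsilyloxy)dihydrofuran-2(3H)-one; 22 (3R,4E,8Z)-3-(tert-butyldimethylsilyloxy)-4,8-dimethyl-10-[(E)-ArCH=CHCH2O]deca-4,8-dienal
Product: 23 (4S,5R)-3-{(3R,4E,8Z)-3-(tert-butyldimethylsilyloxy)-1-hydroxy-4,8-dimethyl-10-[(E)-ArCH=CHCH2O]deca-4,8-dien-1-yl}-5-(2-methylprop-1-en-1-yl)-4-(triethylsilyloxy)dihydrofuran-2(3H)-one (epimers at C3 and at the carbinol carbon)
Conditions: LiN(SiMe3)2 (1.1 equiv), THF, −78 °C; then 22 (1.1 equiv), −78 °C; AcOH quench at −78 °C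
Reagents that add atoms: none
Why: Lithium enolate aldol addition at C3 of the lactone at −78 °C, where β-silyloxy γ-lactone enolates (as in silylated 2-deoxyribonolactone) are known to persist without β-elimination; the two new centres are erased in step 18, so their mixture does not matter.

Step 18
Reactants: 23 the aldol adducts of step 17
Product: 25 (3E,4S,5R)-3-{(3R,4E,8Z)-3-(tert-butyldimethylsilyloxy)-4,8-dimethyl-10-[(E)-ArCH=CHCH2O]deca-4,8-dien-1-ylidene}-5-(2-methylprop-1-en-1-yl)-4-(triethylsilyloxy)dihydrofuran-2(3H)-one, via mesylate 24 (not isolated)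
Conditions: MeSO2Cl (1.5 equiv), Et3N (3 equiv), CH2Cl2, 0 °C; then DBU (2.5 equiv), 0 °C → rt
Reagents that add atoms: none
Why: Mesylation and DBU-induced E1cB elimination give the conjugated alkylidene lactone, and the E isomer (chain trans to the lactone carbonyl) is expected as the thermodynamically preferred outcome of this enolate pathway.

Step 19
Reactants: 25 the E-alkylidene lactone of step 18
Product: 26 (3E,4S,5R)-3-{(3R,4E,8Z)-3-(tert-butyldimethylsilyloxy)-4,8-dimethyl-10-[(E)-ArCH=CHCH2O]deca-4,8-dien-1-ylidene}-4-hydroxy-5-(2-methylprop-1-en-1-yl)dihydrofuran-2(3H)-one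
Conditions: HF·pyridine, pyridine, THF, 0 °C
Reagents that add atoms: none
Why: Buffered HF·pyridine removes a triethylsilyl ether much faster than a secondary tert-butyldimethylsilyl or an aryl triisopropylsilyl ether (selective desilylation).

Step 20
Reactants: 26 the C4 alcohol of step 19
Product: 27 (3E,4S,5R)-4-acetoxy-3-{(3R,4E,8Z)-3-(tert-butyldimethylsilyloxy)-4,8-dimethyl-10-[(E)-ArCH=CHCH2O]deca-4,8-dien-1-ylidene}-5-(2-methylprop-1-en-1-yl)dihydrofuran-2(3H)-one
Conditions: Ac2O (3 equiv), pyridine (6 equiv), DMAP (0.1 equiv), CH2Cl2, 0 °C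
Reagents that add atoms: acetic anhydride, CC(=O)OC(C)=O
Why: DMAP-catalysed acetylation of the allylic secondary alcohol, the usual way to acetates of Morita–Baylis–Hillman-type alcohols, run cold to avoid SN2' attack by the amine.

Step 21
Reactants: 27 the C4 acetate of step 20
Product: 28 (3E,4S,5R)-4-acetoxy-3-[(3R,4E,8Z)-3-hydroxy-10-{[(2E)-3-(4-hydroxyphenyl)prop-2-en-1-yl]oxy}-4,8-dimethyldeca-4,8-dien-1-ylidene]-5-(2-methylprop-1-en-1-yl)dihydrofuran-2(3H)-one (CNP0237370.1)
Conditions: Bu4NF (4 equiv), AcOH (4 equiv), THF, 0 °C → rt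
Reagents that add atoms: none
Why: Fluoride cleaves both remaining Si–O bonds, and buffering with acetic acid keeps the medium non-basic so that the C4 acetate and the alkylidene lactone survive (global desilylation).

Compound list
1 | 2-methylbut-3-yn-2-ol | CC(C)(O)C#C | starting material
2 | 4-methylpent-2-yne-1,4-diol | CC(C)(O)C#CCO | intermediate
3 | (2E)-4-methylpent-2-ene-1,4-diol | CC(C)(O)/C=C/CO | intermediate
4 | (2E)-4-hydroxy-4-methylpent-2-enal | CC(C)(O)/C=C/C=O | intermediate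
5 | methyl (3E)-2-methyl-5-oxopent-3-en-2-yl carbonate | COC(=O)OC(C)(C)/C=C/C=O | intermediate
6 | 1-[(4R)-4-benzyl-2-thioxo-1,3-thiazolidin-3-yl]ethan-1-one | CC(=O)N1C(=S)SC[C@H]1Cc1ccccc1 | starting material
7 | (3S,4E)-1-[(4R)-4-benzyl-2-thioxo-1,3-thiazolidin-3-yl]-3-hydroxy-6-(methoxycarbonyloxy)-6-methylhept-4-en-1-one | O[C@H](/C=C/C(C)(C)OC(=O)OC)CC(=O)N1C(=S)SC[C@H]1Cc1ccccc1 | intermediate
8 | (3S,4E)-1-[(4R)-4-benzyl-2-thioxo-1,3-thiazolidin-3-yl]-6-(methoxycarbonyloxy)-6-methyl-3-(triethylsilyloxy)hept-4-en-1-one | CC[Si](CC)(CC)O[C@H](/C=C/C(C)(C)OC(=O)OC)CC(=O)N1C(=S)SC[C@H]1Cc1ccccc1 | intermediate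
9 | (3S,4E)-6-(methoxycarbonyloxy)-6-methyl-3-(triethylsilyloxy)hept-4-enoic acid | CC[Si](CC)(CC)O[C@H](/C=C/C(C)(C)OC(=O)OC)CC(=O)O | intermediate
10 | (4S,5R)-5-(2-methylprop-1-en-1-yl)-4-(triethylsilyloxy)dihydrofuran-2(3H)-one | CC[Si](CC)(CC)O[C@H]1CC(=O)O[C@@H]1C=C(C)C | intermediate
11 | methyl (2E)-3-(4-hydroxyphenyl)prop-2-enoate (methyl p-coumarate) | COC(=O)/C=C/c1ccc(O)cc1 | starting material
12 | methyl (2E)-3-[4-(triisopropylsilyloxy)phenyl]prop-2-enoate | COC(=O)/C=C/c1ccc(O[Si](C(C)C)(C(C)C)C(C)C)cc1 | intermediate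
13 | (2E)-3-[4-(triisopropylsilyloxy)phenyl]prop-2-en-1-ol | OC/C=C/c1ccc(O[Si](C(C)C)(C(C)C)C(C)C)cc1 | intermediate
14 | nerol, (2Z)-3,7-dimethylocta-2,6-dien-1-ol | CC(C)=CCC/C(C)=C\CO | starting material
15 | neryl bromide, (2Z)-1-bromo-3,7-dimethylocta-2,6-diene | CC(C)=CCC/C(C)=C\CBr | intermediate
16 | triisopropyl{4-[(1E)-3-{[(2Z)-3,7-dimethylocta-2,6-dien-1-yl]oxy}prop-1-en-1-yl]phenoxy}silane | CC(C)=CCC/C(C)=C\COC/C=C/c1ccc(O[Si](C(C)C)(C(C)C)C(C)C)cc1 | intermediate
17 | (2E,6Z)-2,6-dimethyl-8-{[(2E)-3-[4-(triisopropylsilyloxy)phenyl]prop-2-en-1-yl]oxy}octa-2,6-dien-1-ol | OC/C(C)=C/CC/C(C)=C\COC/C=C/c1ccc(O[Si](C(C)C)(C(C)C)C(C)C)cc1 | intermediate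
18 | (2E,6Z)-2,6-dimethyl-8-{[(2E)-3-[4-(triisopropylsilyloxy)phenyl]prop-2-en-1-yl]oxy}octa-2,6-dienal | O=C/C(C)=C/CC/C(C)=C\COC/C=C/c1ccc(O[Si](C(C)C)(C(C)C)C(C)C)cc1 | intermediate
19 | 1-[(4S)-4-benzyl-2-thioxo-1,3-thiazolidin-3-yl]ethan-1-one | CC(=O)N1C(=S)SC[C@@H]1Cc1ccccc1 | starting material
20 | (3R,4E,8Z)-1-[(4S)-4-benzyl-2-thioxo-1,3-thiazolidin-3-yl]-3-hydroxy-4,8-dimethyl-10-{[(2E)-3-[4-(triisopropylsilyloxy)phenyl]prop-2-en-1-yl]oxy}deca-4,8-dien-1-one | O[C@H](CC(=O)N1C(=S)SC[C@@H]1Cc2ccccc2)/C(C)=C/CC/C(C)=C\COC/C=C/c3ccc(O[Si](C(C)C)(C(C)C)C(C)C)cc3 | intermediate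
21 | (3R,4E,8Z)-1-[(4S)-4-benzyl-2-thioxo-1,3-thiazolidin-3-yl]-3-(tert-butyldimethylsilyloxy)-4,8-dimethyl-10-{[(2E)-3-[4-(triisopropylsilyloxy)phenyl]prop-2-en-1-yl]oxy}deca-4,8-dien-1-one | CC(C)(C)[Si](C)(C)O[C@H](CC(=O)N1C(=S)SC[C@@H]1Cc2ccccc2)/C(C)=C/CC/C(C)=C\COC/C=C/c3ccc(O[Si](C(C)C)(C(C)C)C(C)C)cc3 | intermediate
22 | (3R,4E,8Z)-3-(tert-butyldimethylsilyloxy)-4,8-dimethyl-10-{[(2E)-3-[4-(triisopropylsilyloxy)phenyl]prop-2-en-1-yl]oxy}deca-4,8-dienal | CC(C)(C)[Si](C)(C)O[C@H](CC=O)/C(C)=C/CC/C(C)=C\COC/C=C/c1ccc(O[Si](C(C)C)(C(C)C)C(C)C)cc1 | intermediate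
23 | (4S,5R)-3-[(3R,4E,8Z)-3-(tert-butyldimethylsilyloxy)-1-hydroxy-4,8-dimethyl-10-{[(2E)-3-[4-(triisopropylsilyloxy)phenyl]prop-2-en-1-yl]oxy}deca-4,8-dien-1-yl]-5-(2-methylprop-1-en-1-yl)-4-(triethylsilyloxy)dihydrofuran-2(3H)-one, epimers at C3 and C1' | CC[Si](CC)(CC)O[C@H]1C(C(O)C[C@@H](O[Si](C)(C)C(C)(C)C)/C(C)=C/CC/C(C)=C\COC/C=C/c2ccc(O[Si](C(C)C)(C(C)C)C(C)C)cc2)C(=O)O[C@@H]1C=C(C)C | intermediate
24 | methanesulfonate of 23 at the C1' hydroxyl, epimers at C3 and C1' | CC[Si](CC)(CC)O[C@H]1C(C(OS(C)(=O)=O)C[C@@H](O[Si](C)(C)C(C)(C)C)/C(C)=C/CC/C(C)=C\COC/C=C/c2ccc(O[Si](C(C)C)(C(C)C)C(C)C)cc2)C(=O)O[C@@H]1C=C(C)C | intermediate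
25 | (3E,4S,5R)-3-[(3R,4E,8Z)-3-(tert-butyldimethylsilyloxy)-4,8-dimethyl-10-{[(2E)-3-[4-(triisopropylsilyloxy)phenyl]prop-2-en-1-yl]oxy}deca-4,8-dien-1-ylidene]-5-(2-methylprop-1-en-1-yl)-4-(triethylsilyloxy)dihydrofuran-2(3H)-one | CC[Si](CC)(CC)O[C@H]1/C(=C\C[C@@H](O[Si](C)(C)C(C)(C)C)/C(C)=C/CC/C(C)=C\COC/C=C/c2ccc(O[Si](C(C)C)(C(C)C)C(C)C)cc2)C(=O)O[C@@H]1C=C(C)C | intermediate
26 | (3E,4S,5R)-3-[(3R,4E,8Z)-3-(tert-butyldimethylsilyloxy)-4,8-dimethyl-10-{[(2E)-3-[4-(triisopropylsilyloxy)phenyl]prop-2-en-1-yl]oxy}deca-4,8-dien-1-ylidene]-4-hydroxy-5-(2-methylprop-1-en-1-yl)dihydrofuran-2(3H)-one | O[C@H]1/C(=C\C[C@@H](O[Si](C)(C)C(C)(C)C)/C(C)=C/CC/C(C)=C\COC/C=C/c2ccc(O[Si](C(C)C)(C(C)C)C(C)C)cc2)C(=O)O[C@@H]1C=C(C)C | intermediate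
27 | (3E,4S,5R)-4-acetoxy-3-[(3R,4E,8Z)-3-(tert-butyldimethylsilyloxy)-4,8-dimethyl-10-{[(2E)-3-[4-(triisopropylsilyloxy)phenyl]prop-2-en-1-yl]oxy}deca-4,8-dien-1-ylidene]-5-(2-methylprop-1-en-1-yl)dihydrofuran-2(3H)-one | CC(=O)O[C@H]1/C(=C\C[C@@H](O[Si](C)(C)C(C)(C)C)/C(C)=C/CC/C(C)=C\COC/C=C/c2ccc(O[Si](C(C)C)(C(C)C)C(C)C)cc2)C(=O)O[C@@H]1C=C(C)C | intermediate
28 | (3E,4S,5R)-4-acetoxy-3-[(3R,4E,8Z)-3-hydroxy-10-{[(2E)-3-(4-hydroxyphenyl)prop-2-en-1-yl]oxy}-4,8-dimethyldeca-4,8-dien-1-ylidene]-5-(2-methylprop-1-en-1-yl)dihydrofuran-2(3H)-one | CC(=O)O[C@H]1/C(=C\C[C@@H](O)/C(C)=C/CC/C(C)=C\COC/C=C/c2ccc(O)cc2)C(=O)O[C@@H]1C=C(C)C | target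

Total step count: 21
Longest linear sequence: 13 steps (steps 1–8, then 17–21)

Steps most likely to fail

Step 8. What may go wrong is weak facial discrimination when the carboxylate captures the equilibrating π-allyl complex, so that C5 forms as a cis/trans mixture, or proton loss from the allyl unit to a 4,6-diene. The fallback sets out from 8 and comes back at 10; it sets C5 by 1,2-induction in a carbonyl addition instead of by allylic substitution, at the price of the carbonate arm. The auxiliary of 8 is exchanged with MeOH/imidazole in CH2Cl2 to give methyl (3S,4E)-6-(methoxycarbonyloxy)-6-methyl-3-(triethylsilyloxy)hept-4-enoate F1. Ozonolysis (O3, CH2Cl2, −78 °C; Me2S) cuts C4=C5 to methyl (3S)-4-oxo-3-(triethylsilyloxy)butanoate F2. Nozaki–Hiyama–Kishi addition of 1-bromo-2-methylprop-1-ene (CrCl2, NiCl2 cat., DMF), which should follow the Felkin–Anh (1,2-anti) sense of an α-silyloxy aldehyde, gives methyl (3S,4R)-4-hydroxy-6-methyl-3-(triethylsilyloxy)hept-5-enoate F3. This γ-hydroxy ester closes to 10 with PPTS in CH2Cl2.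

Step 18. What may go wrong is formation of an E/Z mixture at C3=C1' in the elimination, or a second, vinylogous elimination in which DBU removes a C2' proton and the C4 silyloxy group is expelled. The fallback sets out from 10 and comes back at 25; it replaces aldol–dehydration by olefination. The enolate of 10 (LiN(i-Pr)2, THF, −78 °C) is C-phosphorylated with ClP(OEt)2 and the phosphonite is oxidised with H2O2 to diethyl [(4R,5R)-5-(2-methylprop-1-en-1-yl)-2-oxo-4-(triethylsilyloxy)oxolan-3-yl]phosphonate F4 (same spatial arrangement at C4 as in 10; the descriptor changes with the phosphorus substituent). A Horner–Wadsworth–Emmons reaction of F4 with 22 under LiCl/DBU in MeCN should give 25 with the E geometry usual for α-phosphono lactones.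

Step 13. What may go wrong is oxidation at the wrong allylic site (both ether CH2 groups are allylic too) or over-oxidation, so that little of the C8-oxygenated material forms. The fallback sets out from 16 and comes back at 18; it degrades and rebuilds the chain terminus. Epoxidation of the terminal, most electron-rich alkene (m-CPBA, NaHCO3, CH2Cl2, −20 °C) gives triisopropyl{4-[(1E)-3-{[(2Z)-5-(3,3-dimethyloxiran-2-yl)-3-methylpent-2-en-1-yl]oxy}prop-1-en-1-yl]phenoxy}silane F5. Cleavage with H5IO6 in THF/Et2O at 0 °C gives (4Z)-4-methyl-6-{[(2E)-3-[4-(triisopropylsilyloxy)phenyl]prop-2-en-1-yl]oxy}hex-4-enal F6. A Wittig reaction of F6 with the stabilised ylide Ph3P=C(CH3)CHO in toluene at 80 °C gives the E enal 18.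

Further compounds
F1 | step 8 | methyl (3S,4E)-6-(methoxycarbonyloxy)-6-methyl-3-(triethylsilyloxy)hept-4-enoate | CC[Si](CC)(CC)O[C@H](/C=C/C(C)(C)OC(=O)OC)CC(=O)OC
F2 | step 8 | methyl (3S)-4-oxo-3-(triethylsilyloxy)butanoate | CC[Si](CC)(CC)O[C@H](C=O)CC(=O)OC
F3 | step 8 | methyl (3S,4R)-4-hydroxy-6-methyl-3-(triethylsilyloxy)hept-5-enoate | CC[Si](CC)(CC)O[C@@H](CC(=O)OC)[C@H](O)C=C(C)C
F4 | step 18 | diethyl [(4R,5R)-5-(2-methylprop-1-en-1-yl)-2-oxo-4-(triethylsilyloxy)oxolan-3-yl]phosphonate | CCOP(=O)(OCC)C1[C@H](O[Si](CC)(CC)CC)[C@@H](C=C(C)C)OC1=O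
F5 | step 13 | triisopropyl{4-[(1E)-3-{[(2Z)-5-(3,3-dimethyloxiran-2-yl)-3-methylpent-2-en-1-yl]oxy}prop-1-en-1-yl]phenoxy}silane | CC1(C)OC1CC/C(C)=C\COC/C=C/c2ccc(O[Si](C(C)C)(C(C)C)C(C)C)cc2
F6 | step 13 | (4Z)-4-methyl-6-{[(2E)-3-[4-(triisopropylsilyloxy)phenyl]prop-2-en-1-yl]oxy}hex-4-enal | O=CCC/C(C)=C\COC/C=C/c1ccc(O[Si](C(C)C)(C(C)C)C(C)C)cc1
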